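## Retrosynthetic overview

- Ring B of target 27 (C1–C4, C4a, C8a) is a 2‑carbomethoxy‑3‑alkylcyclohex‑2‑enone. C2 and C4 are the α‑ and γ‑carbons of one 3‑methylalk‑2‑enoate; C1 and C4a are the acyl carbon and β‑carbon of the enoyl unit C1–C8a=C4a of ring A. Ring B is therefore the 6π‑closure product of the 3‑oxidohexatriene C4=C3–C2=C1(O−)–C8a=C4a.
- Disconnect C1–C2 and C4–C4a together: lithium dienolate of enoate 21 plus ring A acid chloride 17 (C5/C8 trans). α‑C‑Acylation, then electrocyclisation, closes ring B last.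
- Ring A comes from a Diels–Alder reaction of silyl dienyl ether 7 with 5‑menthyloxyfuranone 8 (sets C8 and the absolute configuration). The allylsilane relays C8 to C5 by anti‑SE2′ carboxamidation and moves the alkene to C6=C7. The methoxy group is the leaving group for C8a=C4a.
- The menthyl acetal lactone is a temporary ring: it keeps C8 non‑enolisable, differentiates the two carboxyls and is removed by hydrolysis/oxidation.
- Ring order: ring A (step 5), ring B (step 12). Both C16 chains derive from 1‑bromohexadecane through one stock solution of hexadecylmagnesium bromide 2.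

Key step: step 12

Remark: atom numbers in the text are those of the target (C1 ketone carbon, C2/C3 enone carbons, C4 ring CH2, C4a/C8a ring fusion, C5–C8 ring A).
Assumption: the target SMILES is read as the (4aR,5S,8R,8aS) isomer, i.e. cis ring fusion, with the C8 ester cis and the C5 ester trans to the ring B bonds at C8a and C4a.
Assumption: the Wittig step gives the enol ether as an E/Z mixture; the (3E)‑isomer 7 is separated and carried on.
Assumption: the Grignard reagent 2 is prepared once, titrated and stored under argon as a THF solution; portions of it serve steps 2 and 11.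

## Route

Step 1
Reactants: 1 1‑bromohexadecane
Product: 2 hexadecylmagnesium bromide (titrated stock solution in THF)
Conditions: Mg turnings (1.2 equiv), I2 (cat.), THF, 40 to 65 °C; kept under argon
Reagents that add atoms: magnesium, [Mg]
Why: Insertion of magnesium into a primary alkyl bromide (Grignard reagent formation) is routine, and one stock solution should supply both later organometallic steps.

Step 2
Reactants: 2 hexadecylmagnesium bromide; 3 3‑(trimethylsilyl)prop‑2‑yn‑1‑ol
Product: 5 (E)‑2‑hexadecyl‑3‑(trimethylsilyl)prop‑2‑en‑1‑ol, via cyclic alkenylmagnesium alkoxide 4 (not isolated)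
Conditions: 2 (2.5 equiv), 3, CuI (10 mol%), Et2O–THF, reflux; aq NH4Cl
Reagents that add atoms: none
Why: Copper‑catalysed anti‑carbomagnesiation of a propargylic alcohol should deliver the alkyl group to C2 and hold the new C–Mg bond in an alkoxide chelate cis to CH2O, so protonolysis leaves silicon cis to the chain, which later places silicon on the outside of the diene.

Step 3
Reactants: 5 (E)‑2‑hexadecyl‑3‑(trimethylsilyl)prop‑2‑en‑1‑ol
Product: 6 (E)‑2‑hexadecyl‑3‑(trimethylsilyl)prop‑2‑enal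
Conditions: activated MnO2, CH2Cl2, 23 °C
Reagents that add atoms: none
Why: Allylic alcohol oxidation with MnO2 is neutral and should leave the vinylsilane and its geometry untouched.

Step 4
Reactants: 6 (E)‑2‑hexadecyl‑3‑(trimethylsilyl)prop‑2‑enal
Product: 7 [(1E,3E)‑2‑hexadecyl‑4‑methoxybuta‑1,3‑dien‑1‑yl]trimethylsilane
Conditions: MeOCH2PPh3Cl, KOt‑Bu, THF, 0 °C to 23 °C; separation of the (3E)‑isomer
Reagents that add atoms: (methoxymethyl)triphenylphosphonium chloride, COC[P+](c1ccccc1)(c1ccccc1)c1ccccc1.[Cl-]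
Why: Wittig methoxymethylenation of the aldehyde should give the 1‑methoxydiene, whose methoxy group is the later leaving group for the C8a=C4a double bond.

Step 5
Reactants: 7 [(1E,3E)‑2‑hexadecyl‑4‑methoxybuta‑1,3‑dien‑1‑yl]trimethylsilane; 8 (5R)‑5‑[(1R,2S,5R)‑menthyloxy]furan‑2(5H)‑one
Product: 9 (3R,3aR,4S,7S,7aR)‑5‑hexadecyl‑3‑[(1R,2S,5R)‑menthyloxy]‑7‑methoxy‑4‑(trimethylsilyl)‑3a,4,7,7a‑tetrahydro‑2‑benzofuran‑1(3H)‑one (SiMe3 and OMe cis to the lactone ring)
Conditions: toluene, BHT (cat.), 110 °C, sealed tube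
Reagents that add atoms: none
Why: The thermal Diels–Alder reaction of the 5‑alkoxybutenolide should occur endo and anti to the menthyloxy group, with the methoxy‑bearing diene terminus bonding to the lactone α‑carbon (ortho rule), which sets C8 in absolute terms, the adjacent C–Si centre cis to it and the cis ring fusion.

Step 6
Reactants: 9 Diels–Alder adduct
Product: 11 (3R,3aR,6R,7S,7aR)‑5‑hexadecyl‑3‑[(1R,2S,5R)‑menthyloxy]‑7‑methoxy‑1‑oxo‑1,3,3a,6,7,7a‑hexahydro‑2‑benzofuran‑6‑carboxamide, via N‑chlorosulfonyl N‑silyl amide 10 (not isolated)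
Conditions: ClSO2NCO, CH2Cl2, −78 °C to −20 °C; then aq NaHCO3, 0 °C
Reagents that add atoms: chlorosulfonyl isocyanate, O=C=NS(Cl)(=O)=O
Why: Electrophilic substitution of the allylsilane by chlorosulfonyl isocyanate with allyl transposition (anti‑SE2′, attack on the face opposite silicon) should create C5 trans to the C8 substituent and move the alkene to C6=C7, and hydrolysis of the N‑chlorosulfonyl group leaves the primary amide.

Step 7
Reactants: 11 methoxy lactone amide
Product: 12 (3R,3aR,6S)‑5‑hexadecyl‑3‑[(1R,2S,5R)‑menthyloxy]‑1‑oxo‑1,3,3a,6‑tetrahydro‑2‑benzofuran‑6‑carboxamide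
Conditions: DBU, toluene, 70 °C
Reagents that add atoms: none
Why: E1cB elimination of methanol from the β‑methoxy lactone should form C8a=C4a without epimerisation, because only the lactone α‑hydrogen is acidic (C8 carries an acetal carbon, C5 a weakly acidifying carboxamide).

Step 8
Reactants: 12 butenolide amide
Product: 14 methyl (3aR,6S)‑5‑hexadecyl‑3‑hydroxy‑1‑oxo‑1,3,3a,6‑tetrahydro‑2‑benzofuran‑6‑carboxylate (lactol; both C3 epimers), via imidate tetrafluoroborate 13 (not isolated)
Conditions: Me3OBF4, CH2Cl2, 23 °C; then 1 M aq HCl, THF, 40 °C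
Reagents that add atoms: trimethyloxonium tetrafluoroborate, C[O+](C)C.F[B-](F)(F)F; water, O
Why: O‑Methylation of the primary amide and hydrolysis of the imidate salt should give the methyl ester, while the same aqueous acid hydrolyses the menthyl pseudo‑ester to the lactol.

Step 9
Reactants: 14 lactol ester
Product: 16 (3S,6R)‑4‑hexadecyl‑3,6‑bis(methoxycarbonyl)cyclohexa‑1,4‑diene‑1‑carboxylic acid, via cyclic anhydride 15 (not isolated)
Conditions: Dess–Martin periodinane, CH2Cl2, 0 °C to 23 °C; then MeOH, 23 °C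
Reagents that add atoms: methanol, CO
Why: Oxidation of the lactol should give the alkylidenesuccinic‑type anhydride, which methanol opens at the non‑conjugated carbonyl (as with itaconic anhydride), so C8 receives its methyl ester and the conjugated C1 carboxyl stays free.

Step 10
Reactants: 16 diene acid
Product: 17 dimethyl (1R,4S)‑2‑(chlorocarbonyl)‑5‑hexadecylcyclohexa‑2,5‑diene‑1,4‑dicarboxylate (acid chloride of 16)
Conditions: (COCl)2, DMF (cat.), CH2Cl2, 0 °C
Reagents that add atoms: oxalyl chloride, ClC(=O)C(Cl)=O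
Why: Vilsmeier‑type chlorination under base‑free conditions should convert the only free acid into the acid chloride without epimerising the doubly allylic C5 and C8 centres.

Step 11
Reactants: 2 hexadecylmagnesium bromide; 18 methyl but‑2‑ynoate
Product: 21 methyl (E)‑3‑methylnonadec‑2‑enoate, via hexadecylcopper 19 (not isolated), via alkenylcopper adduct 20 (not isolated)
Conditions: 2, CuBr·SMe2, THF, −40 °C; then 18, −78 °C; aq NH4Cl
Reagents that add atoms: none
Why: syn‑Carbocupration of the 2‑ynoate and stereoretentive protonolysis should give the (E)‑enoate with the methyl group cis to the ester, the position from which the amide base later removes the γ‑proton.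

Step 12
Reactants: 17 ring A acid chloride; 21 methyl (E)‑3‑methylnonadec‑2‑enoate
Product: 27 trimethyl (4aR,5S,8R,8aS)‑3,6‑dihexadecyl‑1‑oxo‑1,4,4a,5,8,8a‑hexahydronaphthalene‑2,5,8‑tricarboxylate, via lithium dienolate 22 (not isolated), via acylated keto ester 23 (not isolated), via lithium trienolate 24 (not isolated), via ring‑closed lithium enolate 25 (not isolated), via extended lithium enolate 26 (not isolated)
Conditions: 21 (2.1 equiv), LiN(i‑Pr)2 (2.05 equiv), THF–DMPU, −78 °C; 17, −78 °C; t‑BuOH (0.2 equiv), −78 °C to 25 °C; AcOH, −78 °C; silica gel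
Reagents that add atoms: none
Why: Proposed new method: dienolate 22 (from removal of the CH3 proton syn to the ester) should be C‑acylated at its α‑carbon by 17 (C1–C2) to give keto ester 23, whose doubly activated C2–H is removed by the second equivalent of 22 to give the lithium‑chelated trienolate 24 (O− syn to CO2Me, so C3 and C8a are cis on C1=C2), and this 3‑oxidohexatriene C4=C3–C2=C1(O−)–C8a=C4a should close by thermal disrotatory 6π‑electrocyclisation (equally a 6‑endo‑trig vinylogous Michael addition) to form C4–C4a and enolate 25. The closest known reactions are the α‑selective C‑acylation of lithium ester enolates and dienolates by acid chlorides, anion‑accelerated 6π‑electrocyclisations of acceptor‑substituted hexatrienes, and the Staunton–Weinreb and Hauser annulations as benzo‑fused Michael–Claisen counterparts; their union on an aliphatic dienolate and a dienoyl chloride is what is new. C4a should be set by approach of C4 to the face of C8a=C4a anti to the adjacent C5 ester (C5 preset S), and C8a by kinetic protonation of 25 on the face anti to the C8 ester, which gives the cis ring fusion. The t‑BuOH shuttle then moves the charge into the extended C1–C4 enolate 26, in which C8a can no longer epimerise, and acidic quench followed by equilibration on silica should give the conjugated enone 27. The step needs α‑ over γ‑acylation and 1,2‑ over 1,4‑attack (innate for lithium dienolates with acid chlorides), deprotonation at C2 before C5 or C8 (C2–H of the 1,3‑dicarbonyl is the most acidic site and the monoanion resists further deprotonation), and 6π‑closure over other modes (the only other alkene, C6=C7, is insulated by sp3 C5 and C8).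

## Compound list

1 | 1‑bromohexadecane | CCCCCCCCCCCCCCCCBr | starting material
2 | hexadecylmagnesium bromide | CCCCCCCCCCCCCCCC[Mg]Br | intermediate
3 | 3‑(trimethylsilyl)prop‑2‑yn‑1‑ol | C[Si](C)(C)C#CCO | starting material
4 | cyclic alkenylmagnesium alkoxide | C[Si](C)(C)C1=C(CCCCCCCCCCCCCCCC)CO[Mg]1 | intermediate
5 | (E)‑2‑hexadecyl‑3‑(trimethylsilyl)prop‑2‑en‑1‑ol | C[Si](C)(C)/C=C(/CO)CCCCCCCCCCCCCCCC | intermediate
6 | (E)‑2‑hexadecyl‑3‑(trimethylsilyl)prop‑2‑enal | C[Si](C)(C)/C=C(/C=O)CCCCCCCCCCCCCCCC | intermediate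
7 | [(1E,3E)‑2‑hexadecyl‑4‑methoxybuta‑1,3‑dien‑1‑yl]trimethylsilane | C[Si](C)(C)/C=C(/C=C/OC)CCCCCCCCCCCCCCCC | intermediate
8 | (5R)‑5‑[(1R,2S,5R)‑menthyloxy]furan‑2(5H)‑one | O=C1C=C[C@H](O[C@@H]2C[C@H](C)CC[C@H]2C(C)C)O1 | starting material
9 | (3R,3aR,4S,7S,7aR)‑5‑hexadecyl‑3‑menthyloxy‑7‑methoxy‑4‑(trimethylsilyl)‑3a,4,7,7a‑tetrahydro‑2‑benzofuran‑1(3H)‑one | CCCCCCCCCCCCCCCCC1=C[C@H](OC)[C@@H]2C(=O)O[C@@H](O[C@@H]3C[C@H](C)CC[C@H]3C(C)C)[C@@H]2[C@@H]1[Si](C)(C)C | intermediate
10 | N‑chlorosulfonyl N‑trimethylsilyl amide of 11 | CCCCCCCCCCCCCCCCC1=C[C@H]2[C@H](O[C@@H]3C[C@H](C)CC[C@H]3C(C)C)OC(=O)[C@H]2[C@@H](OC)[C@@H]1C(=O)N([Si](C)(C)C)S(Cl)(=O)=O | intermediate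
11 | (3R,3aR,6R,7S,7aR)‑5‑hexadecyl‑3‑menthyloxy‑7‑methoxy‑1‑oxo‑1,3,3a,6,7,7a‑hexahydro‑2‑benzofuran‑6‑carboxamide | CCCCCCCCCCCCCCCCC1=C[C@H]2[C@H](O[C@@H]3C[C@H](C)CC[C@H]3C(C)C)OC(=O)[C@H]2[C@@H](OC)[C@@H]1C(N)=O | intermediate
12 | (3R,3aR,6S)‑5‑hexadecyl‑3‑menthyloxy‑1‑oxo‑1,3,3a,6‑tetrahydro‑2‑benzofuran‑6‑carboxamide | CCCCCCCCCCCCCCCCC1=C[C@H]2[C@H](O[C@@H]3C[C@H](C)CC[C@H]3C(C)C)OC(=O)C2=C[C@@H]1C(N)=O | intermediate
13 | O‑methyl imidate tetrafluoroborate of 12 | CCCCCCCCCCCCCCCCC1=C[C@H]2[C@H](O[C@@H]3C[C@H](C)CC[C@H]3C(C)C)OC(=O)C2=C[C@@H]1C(OC)=[NH2+].F[B-](F)(F)F | intermediate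
14 | methyl (3aR,6S)‑5‑hexadecyl‑3‑hydroxy‑1‑oxo‑1,3,3a,6‑tetrahydro‑2‑benzofuran‑6‑carboxylate (C3 epimers) | CCCCCCCCCCCCCCCCC1=C[C@H]2C(O)OC(=O)C2=C[C@@H]1C(=O)OC | intermediate
15 | methyl (3aR,6S)‑5‑hexadecyl‑1,3‑dioxo‑1,3,3a,6‑tetrahydro‑2‑benzofuran‑6‑carboxylate | CCCCCCCCCCCCCCCCC1=C[C@H]2C(=O)OC(=O)C2=C[C@@H]1C(=O)OC | intermediate
16 | (3S,6R)‑4‑hexadecyl‑3,6‑bis(methoxycarbonyl)cyclohexa‑1,4‑diene‑1‑carboxylic acid | CCCCCCCCCCCCCCCCC1=C[C@@H](C(=O)OC)C(C(=O)O)=C[C@@H]1C(=O)OC | intermediate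
17 | dimethyl (1R,4S)‑2‑(chlorocarbonyl)‑5‑hexadecylcyclohexa‑2,5‑diene‑1,4‑dicarboxylate (acid chloride of 16) | CCCCCCCCCCCCCCCCC1=C[C@@H](C(=O)OC)C(C(Cl)=O)=C[C@@H]1C(=O)OC | intermediate
18 | methyl but‑2‑ynoate | CC#CC(=O)OC | starting material
19 | hexadecylcopper | CCCCCCCCCCCCCCCC[Cu] | intermediate
20 | methyl (Z)‑2‑cuprio‑3‑methylnonadec‑2‑enoate | CCCCCCCCCCCCCCCC/C(C)=C(\[Cu])C(=O)OC | intermediate
21 | methyl (E)‑3‑methylnonadec‑2‑enoate | CCCCCCCCCCCCCCCC/C(C)=C/C(=O)OC | intermediate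
22 | lithium dienolate of 21 | [Li+].[O-]C(OC)=CC(=C)CCCCCCCCCCCCCCCC | intermediate
23 | α‑acylated keto ester (methyl 2‑acyl‑3‑methylidenenonadecanoate; both C2 epimers) | CCCCCCCCCCCCCCCCC1=C[C@@H](C(=O)OC)C(C(=O)C(C(=O)OC)C(=C)CCCCCCCCCCCCCCCC)=C[C@@H]1C(=O)OC | intermediate
24 | lithium trienolate of 23 | [Li+].CCCCCCCCCCCCCCCCC1=C[C@@H](C(=O)OC)C(C([O-])=C(C(=O)OC)C(=C)CCCCCCCCCCCCCCCC)=C[C@@H]1C(=O)OC | intermediate
25 | ring‑closed lithium enolate (C1=C8a) | [Li+].CCCCCCCCCCCCCCCCC1=C[C@@H](C(=O)OC)C2=C([O-])C(C(=O)OC)=C(CCCCCCCCCCCCCCCC)C[C@H]2[C@@H]1C(=O)OC | intermediate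
26 | extended lithium enolate (C1–C4) | [Li+].CCCCCCCCCCCCCCCCC1=C[C@@H](C(=O)OC)[C@H]2C([O-])=C(C(=O)OC)C(CCCCCCCCCCCCCCCC)=C[C@H]2[C@@H]1C(=O)OC | intermediate
27 | trimethyl (4aR,5S,8R,8aS)‑3,6‑dihexadecyl‑1‑oxo‑1,4,4a,5,8,8a‑hexahydronaphthalene‑2,5,8‑tricarboxylate | CCCCCCCCCCCCCCCCC1=C[C@@H](C(=O)OC)[C@H]2C(=O)C(C(=O)OC)=C(CCCCCCCCCCCCCCCC)C[C@H]2[C@@H]1C(=O)OC | target

## Step count and risks

Total step count: 12. Longest linear sequence: 11 steps (steps 1–10 and 12).

Steps most likely to fail: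

1. Step 12 (Proposed new method). Proton transfer from the acidic C5–H of 17 to the dienolate (ketene formation, loss of C5 configuration) may compete with C‑acylation. O‑acylation may intervene, the electrocyclisation may be too slow, or facial control at C4a or the cis protonation at C8a may be poor. Fallback with known reaction types, setting out from 16 and 21 and coming back at 27: 16 is esterified with TMSCHN2 to the trimethyl ester F1, and 21 is converted (LiN(i‑Pr)2, then TBSCl) into the silyl dienolate F2. A Lewis‑acid‑promoted vinylogous Mukaiyama–Michael addition (TBSOTf or TiCl4, CH2Cl2, −78 °C) of F2 to F1 should form C4–C4a by γ‑attack anti to the C5 ester under base‑free conditions, giving the tetraester F3. A Dieckmann condensation of F3 through its γ‑deprotonated dienolate (KOt‑Bu, THF, 0 °C; acidic quench) then closes C1–C2 to give 27.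

2. Step 6. The isocyanate may instead undergo [2+2] addition with retention of silicon (β‑lactam), or the substitution may proceed with poor facial or regiochemical control. Fallback setting out from 9 and coming back at 14: a Hosomi–Sakurai hydroxymethylation (paraformaldehyde, BF3·OEt2, CH2Cl2, −78 °C; anti‑SE2′) should give the homoallylic alcohol F4. DBU then eliminates methanol to give the butenolide alcohol F5 (C5 bears no acidifying group at this stage). Oxidation (Dess–Martin periodinane, then NaClO2/NaH2PO4/2‑methylbut‑2‑ene) gives the acid F6, TMSCHN2 gives the methyl ester F7, and aqueous HCl in THF hydrolyses the menthyl acetal to 14.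

3. Step 9. The alkylidene anhydride may isomerise to the endocyclic maleic‑type anhydride, C8 may epimerise through the open aldehyde form of 14, or the 1,4‑diene may be over‑oxidised towards the arene. Fallback setting out from 14 and coming back at 16: Pinnick oxidation of the lactol (NaClO2, NaH2PO4, 2‑methylbut‑2‑ene, t‑BuOH–H2O) should give the diacid F8 without passing through an anhydride. Chemoselective Fischer esterification of the non‑conjugated carboxyl (MeOH, cat. Me3SiCl, 0 °C) then gives 16.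

## Further compounds

F1 | step 12 | trimethyl (3S,6R)‑4‑hexadecylcyclohexa‑1,4‑diene‑1,3,6‑tricarboxylate | CCCCCCCCCCCCCCCCC1=C[C@@H](C(=O)OC)C(C(=O)OC)=C[C@@H]1C(=O)OC
F2 | step 12 | tert‑butyldimethylsilyl dienolate of 21 (1‑methoxy‑1‑silyloxy‑3‑hexadecylbuta‑1,3‑diene) | COC(O[Si](C)(C)C(C)(C)C)=CC(=C)CCCCCCCCCCCCCCCC
F3 | step 12 | vinylogous Michael adduct (tetraester; C8a unassigned) | CCCCCCCCCCCCCCCCC1=C[C@@H](C(=O)OC)C(C(=O)OC)[C@@H](CC(CCCCCCCCCCCCCCCC)=CC(=O)OC)[C@@H]1C(=O)OC
F4 | step 6 | homoallylic alcohol (C5 hydroxymethyl; methoxy lactone acetal) | CCCCCCCCCCCCCCCCC1=C[C@H]2[C@H](O[C@@H]3C[C@H](C)CC[C@H]3C(C)C)OC(=O)[C@H]2[C@@H](OC)[C@@H]1CO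
F5 | step 6 | butenolide alcohol | CCCCCCCCCCCCCCCCC1=C[C@H]2[C@H](O[C@@H]3C[C@H](C)CC[C@H]3C(C)C)OC(=O)C2=C[C@@H]1CO
F6 | step 6 | butenolide carboxylic acid | CCCCCCCCCCCCCCCCC1=C[C@H]2[C@H](O[C@@H]3C[C@H](C)CC[C@H]3C(C)C)OC(=O)C2=C[C@@H]1C(O)=O
F7 | step 6 | butenolide methyl ester | CCCCCCCCCCCCCCCCC1=C[C@H]2[C@H](O[C@@H]3C[C@H](C)CC[C@H]3C(C)C)OC(=O)C2=C[C@@H]1C(=O)OC
F8 | step 9 | (3S,6R)‑4‑hexadecyl‑3‑(methoxycarbonyl)cyclohexa‑1,4‑diene‑1,6‑dicarboxylic acid | CCCCCCCCCCCCCCCCC1=C[C@@H](C(O)=O)C(C(O)=O)=C[C@@H]1C(=O)OC
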